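The earlier runs and the new flask were computed with made-up constants, and the scatter is random.

Begin at the late end of the flask, at 20 h, and ask how many halvings of the unexchanged complex fit in before then.

| setting | theta | flask |
|---|---|---|
| starting complex | 1.9 M | 0.93 M |
| gas | 30 mM (held) | 30 mM (held) |
| remark | run made earlier |  |
| time |  | 20 h |

theta run (percent of the starting complex charged)

| time / h | complex with one exchanged / % |
|---|---|
| 0.333 | 5.8 |
| 0.500 | 7.6 |
| 0.833 | 13.3 |
| 1.33 | 19.1 |
| 2.50 | 33.8 |
| 4.00 | 48.2 |

(each reading ± 0.5 percentage points)

- at the start none of the gas is in solution

- time up to 20 h at which complex with one exchanged stands highest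
- the amount of complex with one exchanged, in percent of the starting complex charged, at that time

From the last theta reading, which carries its scatter and counts the exchanged part as complex with one exchanged, you get

H = 4.00 h × ln 2 / (−ln(1 − 48.2%)) = 4.22 h

This H is the half-life of the charge: the time in which the unexchanged part falls to half.

Turn the time first. By hand, the flask at 20 h holds

n = 20 h / H = 4.74 halvings, leaving 3.73% unexchanged.

My reckoning therefore puts 96.3% of the charge through the exchange by then. Now turn the charge, from 1.9 M to 0.93 M, with the gas held at 30 mM. By hand, H stays put if each complex falls at its own steady rate, but the theta run shows one charge, so its readings can't test that.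

The forecast gives 20 h (from 17 h to 20 h) and 96% (from 80% to 98.5%), holding that “nothing consumes the product, so it should rise monotonically”.

The flask peaks at 6.10 h with 67.7%, and complex with two exchanged already stands at 18.8% then.

    starting complex + incoming ligand → leaving ligand + complex with one exchanged (k = 1.10 M⁻¹ min⁻¹)
    complex with one exchanged + incoming ligand → leaving ligand + complex with two exchanged (k = 0.0600 M⁻¹ min⁻¹)
    starting complex ⇌ dormant form (K = 1.80, k = 0.0360 min⁻¹)
    gas ⇌ incoming ligand, rate k4*(csat - [incoming ligand]) (kL = 0.200 min⁻¹)

At that time the flask's unexchanged part is 3.69% starting complex plus 9.80% dormant form, so its own half-life is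

H′ = 6.10 h × ln 2 / (−ln(3.69% + 9.80%)) = 2.11 h

That is about half of H, close to the ratio of the charges. Scaling H by that ratio gives

H × 0.93 M / 1.9 M = 2.06 h

For a neighbour flask, the same charge left until 8.0 h, this reckons 6.78% unexchanged, and that neighbour flask holds 1.67% starting complex plus 4.59% dormant form, together 6.26%.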